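**Strategy.** The route rests on cutting the bond between the carbinol carbon (benzylic to the terminal guaiacyl ring) and the adjacent CH(CH2OH) carbon (benzylic to the tetrasubstituted ring, ortho to its phenol). This anti 1,3-diol is an aldol retron: the CH2OH carbon is raised to an imide carbonyl, which acidifies the ring-bound CH2, and the carbinol carbon becomes the non-enolisable aldehyde of O-benzylvanillin. One magnesium-catalysed, auxiliary-controlled anti-aldol of the N-arylacetyl (R)-4-benzyloxazolidinone, which already carries the complete trans-dibenzylbutyrolactone, joins the two halves and sets both new stereocentres; reduction and hydrogenolysis then finish.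

Key step: step 11

Remark 1: compounds 1, 5, 6, 11, 17 and 20 and all reagents are taken as commercial.
Remark 2: the sense of induction in step 11 is assigned from the chelated-enolate model of magnesium-catalysed oxazolidinone anti-aldols (attack anti to the C4 substituent, as in alkylations), which calls for the (R)-auxiliary. In the Why lines, C1 is the carbinol carbon and C2 the CH(CH2OH) carbon of the propanediol unit.

**Step 1**
Reactants: 1 4-bromo-2-methoxyphenol
Product: 2 1-(allyloxy)-4-bromo-2-methoxybenzene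
Conditions: allyl bromide, K2CO3, acetone, reflux
Reagents that add atoms: allyl bromide, C=CCBr
Why: Williamson O-allylation of the phenoxide (SN2) should be clean; no stereocentre is involved.

**Step 2**
Reactants: 2 1-(allyloxy)-4-bromo-2-methoxybenzene
Product: 3 2-allyl-4-bromo-6-methoxyphenol
Conditions: N,N-diethylaniline, 200 °C
Reagents that add atoms: none
Why: The aromatic Claisen rearrangement ([3,3]-sigmatropic shift, then tautomerisation) can deliver the allyl group only to C6, because the other ortho position carries OMe and the para position carries Br.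

**Step 3**
Reactants: 3 2-allyl-4-bromo-6-methoxyphenol
Product: 4 1-allyl-2-(benzyloxy)-5-bromo-3-methoxybenzene
Conditions: BnBr, K2CO3, DMF, rt
Reagents that add atoms: benzyl bromide, BrCc1ccccc1
Why: Williamson O-benzylation protects the phenol for the Grignard, enolate and oxidation steps that follow.

**Step 4**
Reactants: 5 (R)-epichlorohydrin; 6 diethyl malonate
Product: 7 ethyl (1S,5R)-2-oxo-3-oxabicyclo[3.1.0]hexane-1-carboxylate
Conditions: NaOEt, EtOH, 0 °C to reflux
Reagents that add atoms: none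
Why: In this malonate alkylation–cyclopropanation–lactonisation cascade the malonate opens the epoxide at CH2, the alkoxide re-closes to the transposed epoxide with loss of chloride, the malonate anion opens that epoxide 3-exo-tet at the stereocentre with inversion, and the freed alkoxide lactonises, so (R)-5 should give the cis-fused (1S,5R) lactone.

**Step 5**
Reactants: 4 1-allyl-2-(benzyloxy)-5-bromo-3-methoxybenzene; 7 ethyl (1S,5R)-2-oxo-3-oxabicyclo[3.1.0]hexane-1-carboxylate
Product: 9 ethyl (4R)-4-(3-allyl-4-benzyloxy-5-methoxybenzyl)-2-oxooxolane-3-carboxylate, via arylmagnesium bromide 8 (not isolated)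
Conditions: Mg, THF, 40 °C; then CuI (10 mol%), 7, THF, −30 to 0 °C; 1 M HCl
Reagents that add atoms: magnesium, [Mg] (kept only in intermediate 8)
Why: Copper-catalysed homoconjugate (SN2-type) addition of the aryl Grignard reagent to the CH2 of the doubly activated cyclopropane releases a malonate-type enolate; the ring-fusion CH is not touched and becomes C4 (R) of the lactone, while C3 is an inconsequential epimer mixture.

**Step 6**
Reactants: 9 ethyl (4R)-4-(3-allyl-4-benzyloxy-5-methoxybenzyl)-2-oxooxolane-3-carboxylate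
Product: 10 (4R)-4-(3-allyl-4-benzyloxy-5-methoxybenzyl)oxolan-2-one
Conditions: LiCl, DMSO/H2O, 150 °C
Reagents that add atoms: none
Why: Krapcho dealkoxycarbonylation removes the activating ester; C4 is not epimerisable and the allyl and benzyl ether groups should survive the neutral conditions.

**Step 7**
Reactants: 11 [4-(benzyloxy)-3-methoxyphenyl]methanol
Product: 12 1-(benzyloxy)-4-(bromomethyl)-2-methoxybenzene
Conditions: PBr3, Et2O, 0 °C
Reagents that add atoms: phosphorus tribromide, BrP(Br)Br
Why: Bromination of the benzylic alcohol via its phosphite ester (SN2) should give the bromide, which is used fresh.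

**Step 8**
Reactants: 10 (4R)-4-(3-allyl-4-benzyloxy-5-methoxybenzyl)oxolan-2-one; 12 1-(benzyloxy)-4-(bromomethyl)-2-methoxybenzene
Product: 14 (3R,4R)-3-(4-benzyloxy-3-methoxybenzyl)-4-(3-allyl-4-benzyloxy-5-methoxybenzyl)oxolan-2-one, via lithium lactone enolate 13 (not isolated)
Conditions: LiHMDS, THF, −78 °C; then 12, DMPU, −78 to −30 °C
Reagents that add atoms: lithium hexamethyldisilazide, [Li]N([Si](C)(C)C)[Si](C)(C)C (its lithium is kept only in intermediate 13)
Why: Kinetic alkylation of the lactone enolate should occur anti to the C4 arylmethyl group and so set C3 as R (trans-2,3-dibenzylbutyrolactone); the allylic/benzylic CH2 of the allylarene is not acidic enough for LiHMDS.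

**Step 9**
Reactants: 14 (3R,4R)-3-(4-benzyloxy-3-methoxybenzyl)-4-(3-allyl-4-benzyloxy-5-methoxybenzyl)oxolan-2-one
Product: 16 2-[2-benzyloxy-3-methoxy-5-{[(3R,4R)-4-(4-benzyloxy-3-methoxybenzyl)-5-oxooxolan-3-yl]methyl}phenyl]acetic acid, via arylacetaldehyde 15 (not isolated)
Conditions: O3, MeCN/H2O (9:1), 0 °C, Sudan III end point; then NaClO2, NaH2PO4, 2-methyl-2-butene (excess), 0 °C to rt
Reagents that add atoms: ozone, [O-][O+]=O; sodium chlorite, [Na+].[O-]Cl=O
Why: Ozonolysis in wet acetonitrile (water traps the carbonyl oxide, so the aldehyde forms without a reductant) followed by Pinnick oxidation in the same pot should give the acid, because the terminal alkene reacts with ozone far faster than the alkoxyarenes and the scavenger removes HOCl.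

**Step 10**
Reactants: 16 the arylacetic acid; 17 (R)-4-benzyl-1,3-oxazolidin-2-one
Product: 19 (4R)-4-benzyl-3-{2-[2-benzyloxy-3-methoxy-5-{[(3R,4R)-4-(4-benzyloxy-3-methoxybenzyl)-5-oxooxolan-3-yl]methyl}phenyl]acetyl}oxazolidin-2-one, via mixed pivalic anhydride 18 (not isolated)
Conditions: PivCl, Et3N, THF, −20 °C; then 17, LiCl, −20 °C to rt
Reagents that add atoms: pivaloyl chloride, CC(C)(C)C(=O)Cl (kept only in intermediate 18)
Why: N-acylation of the oxazolidinone through the mixed anhydride under LiCl/Et3N needs no strong base, so the lactone α-stereocentre should not epimerise.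

**Step 11**
Reactants: 19 the N-arylacetyl oxazolidinone; 20 4-(benzyloxy)-3-methoxybenzaldehyde
Product: 22 (4R)-4-benzyl-3-[(2S,3R)-2-[2-benzyloxy-3-methoxy-5-{[(3R,4R)-4-(4-benzyloxy-3-methoxybenzyl)-5-oxooxolan-3-yl]methyl}phenyl]-3-(4-benzyloxy-3-methoxyphenyl)-3-(trimethylsilyloxy)propanoyl]oxazolidin-2-one, via chloromagnesium Z-enolate 21 (not isolated)
Conditions: MgCl2 (0.3 equiv), Et3N (2.5 equiv), TMSCl (2 equiv), 20 (1.3 equiv), EtOAc, rt; pH 7 buffer work-up, Et3N-deactivated silica
Reagents that add atoms: chlorotrimethylsilane, C[Si](C)(C)Cl; magnesium chloride, Cl[Mg]Cl (kept only in intermediate 21)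
Why: MgCl2 chelates the two imide carbonyls of 19 so that Et3N removes only the doubly activated ArCH2 proton, giving the chelated Z-enolate 21, which adds to the aldehyde carbon of 20; TMSCl then silylates the magnesium aldolate, which frees the metal for turnover and blocks retro-aldol and epimerisation. The closest known reaction type is the magnesium halide-catalysed direct anti-aldol of chiral N-acyloxazolidinones with aromatic aldehydes (soft-enolisation aldol). No ring is closed. C2 is controlled by the auxiliary, because the aldehyde should meet the face of the chelated enolate opposite the C4 benzyl group of the (R)-oxazolidinone; C1 is controlled by the boat-like magnesium-bound transition state of the Z-enolate, which gives the 2,3-anti relationship. The step needs site selectivity between the imide CH2 and the lactone α-CH, secured by chelation-enhanced acidity under a weak amine base, and reagent control over the remote lactone stereocentres, secured by the auxiliary next to the reacting carbon. Aldehyde 20 cannot enolise or self-condense, and the lactone carbonyl is not activated under these conditions.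

**Step 12**
Reactants: 22 the silylated anti-aldol imide
Product: 24 (3R,4R)-3-(4-benzyloxy-3-methoxybenzyl)-4-{4-benzyloxy-3-[(1R,2R)-1-(4-benzyloxy-3-methoxyphenyl)-1,3-dihydroxypropan-2-yl]-5-methoxybenzyl}oxolan-2-one, via O-trimethylsilyl diol 23 (not isolated)
Conditions: NaBH4, THF/H2O (4:1), 0 °C to rt; then 10% aq. citric acid, rt
Reagents that add atoms: none
Why: Borohydride reduction of the exocyclic imide carbonyl (reductive removal of the auxiliary) should be much faster than attack on the α,β-disubstituted γ-butyrolactone; the silyl ether blocks retro-aldol during reduction and is then hydrolysed by mild acid that should not ionise the benzylic position.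

**Step 13**
Reactants: 24 the tribenzyl diol
Product: 25 (3R,4R)-4-{4-hydroxy-3-[(1R,2R)-1,3-dihydroxy-1-(4-hydroxy-3-methoxyphenyl)propan-2-yl]-5-methoxybenzyl}-3-(4-hydroxy-3-methoxybenzyl)oxolan-2-one
Conditions: H2 (1 atm), 10% Pd/C, EtOAc/EtOH, rt, stopped at 3 equiv uptake
Reagents that add atoms: none
Why: Hydrogenolysis of the three aryl benzyl ethers under neutral conditions should be much faster than cleavage of the secondary benzylic C–OH bond; no stereocentre is affected.

**Compound list**
1 | 4-bromo-2-methoxyphenol | COc1cc(Br)ccc1O | starting material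
2 | 1-(allyloxy)-4-bromo-2-methoxybenzene | COc1cc(Br)ccc1OCC=C | intermediate
3 | 2-allyl-4-bromo-6-methoxyphenol | COc1cc(Br)cc(CC=C)c1O | intermediate
4 | 1-allyl-2-(benzyloxy)-5-bromo-3-methoxybenzene | COc1cc(Br)cc(CC=C)c1OCc1ccccc1 | intermediate
5 | (R)-epichlorohydrin | ClC[C@H]1CO1 | starting material
6 | diethyl malonate | CCOC(=O)CC(=O)OCC | starting material
7 | ethyl (1S,5R)-2-oxo-3-oxabicyclo[3.1.0]hexane-1-carboxylate | CCOC(=O)[C@]12C[C@H]1COC2=O | intermediate
8 | (3-allyl-4-benzyloxy-5-methoxyphenyl)magnesium bromide (not isolated) | C=CCc1cc([Mg]Br)cc(OC)c1OCc1ccccc1 | intermediate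
9 | ethyl (4R)-4-(3-allyl-4-benzyloxy-5-methoxybenzyl)-2-oxooxolane-3-carboxylate (C3 epimers) | CCOC(=O)C1C(=O)OC[C@@H]1Cc1cc(OC)c(OCc2ccccc2)c(CC=C)c1 | intermediate
10 | (4R)-4-(3-allyl-4-benzyloxy-5-methoxybenzyl)oxolan-2-one | C1C(=O)OC[C@@H]1Cc1cc(OC)c(OCc2ccccc2)c(CC=C)c1 | intermediate
11 | [4-(benzyloxy)-3-methoxyphenyl]methanol | OCc1ccc(OCc2ccccc2)c(OC)c1 | starting material
12 | 1-(benzyloxy)-4-(bromomethyl)-2-methoxybenzene | BrCc1ccc(OCc2ccccc2)c(OC)c1 | intermediate
13 | lithium enolate of lactone 10 (not isolated) | C1=C(O[Li])OC[C@@H]1Cc1cc(OC)c(OCc2ccccc2)c(CC=C)c1 | intermediate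
14 | (3R,4R)-3-(4-benzyloxy-3-methoxybenzyl)-4-(3-allyl-4-benzyloxy-5-methoxybenzyl)oxolan-2-one | COc1cc(C[C@H]2C(=O)OC[C@@H]2Cc2cc(OC)c(OCc3ccccc3)c(CC=C)c2)ccc1OCc1ccccc1 | intermediate
15 | 2-[2-benzyloxy-3-methoxy-5-{[(3R,4R)-4-(4-benzyloxy-3-methoxybenzyl)-5-oxooxolan-3-yl]methyl}phenyl]acetaldehyde (not isolated) | COc1cc(C[C@H]2C(=O)OC[C@@H]2Cc2cc(OC)c(OCc3ccccc3)c(CC=O)c2)ccc1OCc1ccccc1 | intermediate
16 | 2-[2-benzyloxy-3-methoxy-5-{[(3R,4R)-4-(4-benzyloxy-3-methoxybenzyl)-5-oxooxolan-3-yl]methyl}phenyl]acetic acid | COc1cc(C[C@H]2C(=O)OC[C@@H]2Cc2cc(OC)c(OCc3ccccc3)c(CC(=O)O)c2)ccc1OCc1ccccc1 | intermediate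
17 | (R)-4-benzyl-1,3-oxazolidin-2-one | O=C1N[C@H](Cc2ccccc2)CO1 | starting material
18 | mixed anhydride of acid 16 with pivalic acid (not isolated) | COc1cc(C[C@H]2C(=O)OC[C@@H]2Cc2cc(OC)c(OCc3ccccc3)c(CC(=O)OC(=O)C(C)(C)C)c2)ccc1OCc1ccccc1 | intermediate
19 | (4R)-4-benzyl-3-{2-[2-benzyloxy-3-methoxy-5-{[(3R,4R)-4-(4-benzyloxy-3-methoxybenzyl)-5-oxooxolan-3-yl]methyl}phenyl]acetyl}oxazolidin-2-one | COc1cc(C[C@H]2C(=O)OC[C@@H]2Cc2cc(OC)c(OCc3ccccc3)c(CC(=O)N3[C@H](Cc4ccccc4)COC3=O)c2)ccc1OCc1ccccc1 | intermediate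
20 | 4-(benzyloxy)-3-methoxybenzaldehyde | O=Cc1ccc(OCc2ccccc2)c(OC)c1 | starting material
21 | chloromagnesium (Z)-enolate of imide 19, Mg also bound to the oxazolidinone C=O (not isolated) | COc1cc(C[C@H]2C(=O)OC[C@@H]2Cc2cc(OC)c(OCc3ccccc3)c(/C=C(\O[Mg]Cl)N3[C@H](Cc4ccccc4)COC3=O)c2)ccc1OCc1ccccc1 | intermediate
22 | (4R)-4-benzyl-3-[(2S,3R)-2-[2-benzyloxy-3-methoxy-5-{[(3R,4R)-4-(4-benzyloxy-3-methoxybenzyl)-5-oxooxolan-3-yl]methyl}phenyl]-3-(4-benzyloxy-3-methoxyphenyl)-3-(trimethylsilyloxy)propanoyl]oxazolidin-2-one | COc1cc(C[C@H]2C(=O)OC[C@@H]2Cc2cc(OC)c(OCc3ccccc3)c([C@H](C(=O)N3[C@H](Cc4ccccc4)COC3=O)[C@@H](O[Si](C)(C)C)c3ccc(OCc4ccccc4)c(OC)c3)c2)ccc1OCc1ccccc1 | intermediate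
23 | (3R,4R)-3-(4-benzyloxy-3-methoxybenzyl)-4-{4-benzyloxy-3-[(1R,2R)-1-(4-benzyloxy-3-methoxyphenyl)-3-hydroxy-1-(trimethylsilyloxy)propan-2-yl]-5-methoxybenzyl}oxolan-2-one (not isolated) | COc1cc(C[C@H]2C(=O)OC[C@@H]2Cc2cc(OC)c(OCc3ccccc3)c([C@H](CO)[C@@H](O[Si](C)(C)C)c3ccc(OCc4ccccc4)c(OC)c3)c2)ccc1OCc1ccccc1 | intermediate
24 | (3R,4R)-3-(4-benzyloxy-3-methoxybenzyl)-4-{4-benzyloxy-3-[(1R,2R)-1-(4-benzyloxy-3-methoxyphenyl)-1,3-dihydroxypropan-2-yl]-5-methoxybenzyl}oxolan-2-one | COc1cc(C[C@H]2C(=O)OC[C@@H]2Cc2cc(OC)c(OCc3ccccc3)c([C@H](CO)[C@@H](O)c3ccc(OCc4ccccc4)c(OC)c3)c2)ccc1OCc1ccccc1 | intermediate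
25 | (3R,4R)-4-{4-hydroxy-3-[(1R,2R)-1,3-dihydroxy-1-(4-hydroxy-3-methoxyphenyl)propan-2-yl]-5-methoxybenzyl}-3-(4-hydroxy-3-methoxybenzyl)oxolan-2-one | COc1cc(C[C@H]2C(=O)OC[C@@H]2Cc2cc(OC)c(O)c([C@H](CO)[C@@H](O)c3ccc(O)c(OC)c3)c2)ccc1O | target

**Step count.** 13 steps in total; the longest linear sequence is 11 steps (1–3, 5, 6, 8–13).

**Steps most likely to fail**

Step 11. The chelated enolate may add with weak or wrong facial and anti selectivity, because the ortho-benzyloxy aryl group on the enolate carbon crowds the boat-like transition state. The electron-rich aldehyde may also add slowly, and the aldolate may revert before it is silylated. The fallback sets out from acid 16 and comes back at diol 24. Acid 16 is coupled with (S)-4-benzyl-1,3-thiazolidine-2-thione (EDC·HCl, DMAP, CH2Cl2) to give the N-arylacetyl thiazolidinethione F1. Its magnesium bromide-catalysed anti-aldol with aldehyde 20 (MgBr2·OEt2 cat., Et3N, TMSCl, EtOAc) runs through a non-chelated thioimide enolate, which should react on the other enolate face relative to its auxiliary (hence the S auxiliary). This should give the silylated anti-aldol thioimide F2 with the same C1/C2 configuration as 22. NaBH4 in THF/EtOH at 0 °C, followed by the citric acid wash, removes the thione auxiliary (more easily than an oxazolidinone) and the silyl group and gives 24.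

Step 12. Hydride may attack the ring carbonyl of the auxiliary at the hindered α-aryl imide (endocyclic cleavage), the lactone may be partly reduced, or retro-aldol may set in once the silyl group is lost under the basic conditions. The fallback sets out from 22 and comes back at 24. LiOH/H2O2 in THF/H2O at 0 °C attacks the exocyclic carbonyl, and any opened lactone re-closes on acidification to pH 3; this should give the β-hydroxy acid F3 with the silyl group lost. BH3·SMe2 in THF at 0 °C then reduces the carboxylic acid much faster than the lactone and gives 24.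

Step 9. Ozone may attack the alkoxyarenes or the benzylic ether positions once the alkene is consumed, the enolisable arylacetaldehyde may condense with itself, and hypochlorous acid may chlorinate the electron-rich rings. The fallback sets out from 14 and comes back at aldehyde 15. OsO4 (cat.) with NMO in acetone/H2O should give the vicinal diol F4 (both carbinol epimers, of no consequence). NaIO4 in THF/pH 7 buffer cleaves it to 15, which is oxidised at once under the Pinnick conditions of step 9 to acid 16.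

**Further compounds**
F1 | step 11 | (4S)-4-benzyl-3-{2-[2-benzyloxy-3-methoxy-5-{[(3R,4R)-4-(4-benzyloxy-3-methoxybenzyl)-5-oxooxolan-3-yl]methyl}phenyl]acetyl}-1,3-thiazolidine-2-thione | COc1cc(C[C@H]2C(=O)OC[C@@H]2Cc2cc(OC)c(OCc3ccccc3)c(CC(=O)N3[C@@H](Cc4ccccc4)CSC3=S)c2)ccc1OCc1ccccc1
F2 | step 11 | (4S)-4-benzyl-3-[(2S,3R)-2-[2-benzyloxy-3-methoxy-5-{[(3R,4R)-4-(4-benzyloxy-3-methoxybenzyl)-5-oxooxolan-3-yl]methyl}phenyl]-3-(4-benzyloxy-3-methoxyphenyl)-3-(trimethylsilyloxy)propanoyl]-1,3-thiazolidine-2-thione | COc1cc(C[C@H]2C(=O)OC[C@@H]2Cc2cc(OC)c(OCc3ccccc3)c([C@H](C(=O)N3[C@@H](Cc4ccccc4)CSC3=S)[C@@H](O[Si](C)(C)C)c3ccc(OCc4ccccc4)c(OC)c3)c2)ccc1OCc1ccccc1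
F3 | step 12 | (2S,3R)-2-[2-benzyloxy-3-methoxy-5-{[(3R,4R)-4-(4-benzyloxy-3-methoxybenzyl)-5-oxooxolan-3-yl]methyl}phenyl]-3-(4-benzyloxy-3-methoxyphenyl)-3-hydroxypropanoic acid | COc1cc(C[C@H]2C(=O)OC[C@@H]2Cc2cc(OC)c(OCc3ccccc3)c([C@H](C(=O)O)[C@@H](O)c3ccc(OCc4ccccc4)c(OC)c3)c2)ccc1OCc1ccccc1
F4 | step 9 | (3R,4R)-3-(4-benzyloxy-3-methoxybenzyl)-4-[4-benzyloxy-3-(2,3-dihydroxypropyl)-5-methoxybenzyl]oxolan-2-one | COc1cc(C[C@H]2C(=O)OC[C@@H]2Cc2cc(OC)c(OCc3ccccc3)c(CC(O)CO)c2)ccc1OCc1ccccc1
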